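**Retrosynthetic overview**

1. Daucane numbers are used: C1 = quaternary ring-fusion carbon with CH3-15, C4 = isopropyl carbinol, C5 = ring-fusion CH, C8 carries CH3-14; α = face of H-5, β = face of CH3-15.
2. Target 23 ⇐ 2-O-acetyl and 6-O-veratroyl esters of the triol from C4-OH-directed reduction of bicyclic epoxy dione 18 (C10-OH carried as its triethylsilyl ether).
3. 18 ⇐ acyclic, farnesane-type epoxy aldehyde ene-trione 14 by a one-flask bicyclization: C10–C1 first (seven-membered ring, thiolate-triggered Michael–aldol), then C4–C5 (five-membered ring, samarium enolate aldol), the two bonds and the order presumed for the daucane cyclase.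
4. 14 ⇐ aldehyde 3 + diketo ylide 10 (α-aminoxylation/Wittig, then double oxidation).
5. 3 ⇐ (2R,3R)-2,3-epoxygeraniol 2 ⇐ geraniol 1 (Sharpless epoxidation of the E-olefin gives the trans-oxirane, which sets C8/C9 and then controls C10, C1, C5 and C4).

Assumption: the target is made exactly as its SMILES reads, i.e. with C7 and C10 on opposite faces of the oxirane (trans-fused, O–C8 β and O–C9 α, written (8R,9R)-8,9-epoxy below); such a ring is strained but its carbocyclic analogues are isolable, and it can only arise by closing the seven-membered ring onto a preformed trans-oxirane.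

**Route**

Step 1
Reactants: 1 geraniol ((2E)-3,7-dimethylocta-2,6-dien-1-ol)
Product: 2 [(2R,3R)-3-methyl-3-(4-methylpent-3-en-1-yl)oxiran-2-yl]methanol
Conditions: Ti(OiPr)4 (5 mol%), D-(−)-diethyl tartrate (7 mol%), t-BuOOH, 4 Å sieves, CH2Cl2, −20 °C
Reagents that add atoms: tert-butyl hydroperoxide, CC(C)(C)OO
Why: Katsuki–Sharpless asymmetric epoxidation of the E-allylic alcohol; syn oxygen transfer keeps CH2OH (later C10) and the chain (C7) trans on the oxirane, and the D-tartrate selects the face that gives (2R,3R), i.e. C9 (R) and C8 (R) of the target.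

Step 2
Reactants: 2 [(2R,3R)-3-methyl-3-(4-methylpent-3-en-1-yl)oxiran-2-yl]methanol
Product: 3 3-[(2R,3R)-3-(hydroxymethyl)-2-methyloxiran-2-yl]propanal
Conditions: O3, CH2Cl2/MeOH, −78 °C; then Me2S, −78 °C → rt
Reagents that add atoms: ozone, [O-][O+]=O
Why: ozonolysis (Criegee) of the only C=C with reductive work-up gives the aldehyde without touching the epoxide stereocentres.

Step 3
Reactants: 4 3-chlorobutan-2-one; 5 triphenylphosphine
Product: 7 3-(triphenylphosphoranylidene)butan-2-one, via phosphonium chloride 6 (not isolated)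
Conditions: toluene, 110 °C; then aq. NaOH, CH2Cl2, rt
Reagents that add atoms: none
Why: SN2 quaternisation of the phosphine and deprotonation of the acyl-stabilised phosphonium salt (Wittig reagent preparation); no stereocentre is involved.

Step 4
Reactants: 7 3-(triphenylphosphoranylidene)butan-2-one; 8 methyl 2-methylpropanoate
Product: 10 6-methyl-2-(triphenylphosphoranylidene)heptane-3,5-dione, via lithium ylide enolate 9 (not isolated)
Conditions: LiN(iPr)2 (2.2 equiv), THF, −78 °C; then 8, −78 → 0 °C; aq. NH4Cl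
Reagents that add atoms: none
Why: γ-deprotonation of the acyl ylide and Claisen-type C-acylation of the ylide enolate by the ester (ylide-anion acylation), the second equivalent of base absorbing the acidic diketone.

Step 5
Reactants: 3 3-[(2R,3R)-3-(hydroxymethyl)-2-methyloxiran-2-yl]propanal; 10 6-methyl-2-(triphenylphosphoranylidene)heptane-3,5-dione
Product: 12 (6E,8R)-8-(anilinooxy)-9-[(2R,3R)-3-(hydroxymethyl)-2-methyloxiran-2-yl]-2,6-dimethylnon-6-ene-3,5-dione, via anilinooxy aldehyde 11 (not isolated)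
Conditions: PhN=O, L-proline (20 mol%), CHCl3, 4 °C; then 10, CH2Cl2, rt
Reagents that add atoms: nitrosobenzene, O=Nc1ccccc1
Why: proline-enamine α-aminoxylation (O-selective nitroso aldol) followed by Wittig olefination with the stabilised ylide, which gives the E-enone; the C6 centre (R, from L-proline) is temporary and is erased in step 7.

Step 6
Reactants: 12 (6E,8R)-8-(anilinooxy)-9-[(2R,3R)-3-(hydroxymethyl)-2-methyloxiran-2-yl]-2,6-dimethylnon-6-ene-3,5-dione
Product: 13 (6E,8R)-8-hydroxy-9-[(2R,3R)-3-(hydroxymethyl)-2-methyloxiran-2-yl]-2,6-dimethylnon-6-ene-3,5-dione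
Conditions: CuSO4·5H2O (30 mol%), MeOH, 0 °C
Reagents that add atoms: none
Why: copper-catalysed N–O bond cleavage of the O-alkyl-N-arylhydroxylamine frees the allylic alcohol, the C–O bond and its configuration being untouched.

Step 7
Reactants: 13 (6E,8R)-8-hydroxy-9-[(2R,3R)-3-(hydroxymethyl)-2-methyloxiran-2-yl]-2,6-dimethylnon-6-ene-3,5-dione
Product: 14 (2S,3R)-3-[(3E)-4,8-dimethyl-2,5,7-trioxonon-3-en-1-yl]-3-methyloxirane-2-carbaldehyde
Conditions: Dess–Martin periodinane (2.5 equiv), NaHCO3, CH2Cl2, 0 °C; used crude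
Reagents that add atoms: none
Why: Dess–Martin oxidation of the primary and the allylic secondary alcohol under buffered conditions gives the epoxy aldehyde and the 2-ene-1,4-dione; C8/C9 are untouched and C6 becomes sp2.

Step 8
Reactants: 14 (2S,3R)-3-[(3E)-4,8-dimethyl-2,5,7-trioxonon-3-en-1-yl]-3-methyloxirane-2-carbaldehyde
Product: 18 (8R,9R)-8,9-epoxy-4β,10α-dihydroxy-5αH-daucane-2,6-dione, via trimethylsilyl enol ether 15 (not isolated), via seven-membered thio-aldolate 16 (not isolated), via ring samarium enolate 17 (not isolated)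
Conditions: Me3SiCl (1.05 equiv), Et3N (1.1 equiv), THF, −20 °C, filtered under Ar; Me2AlSPh (1.2 equiv), THF (0.005 M), −78 °C; then SmI2 (2.4 equiv), THF, −78 → −30 °C; pH 5 citrate buffer, 0 °C
Reagents that add atoms: none
Why: Proposed new method: Me2AlSPh binds the most basic (vinylogous-ester) carbonyl O2 and delivers PhS to the only unhindered β-carbon, C5, through the s-cis enone, so the C1=C2 aluminium enolate has O2 cis to C5 and closes the seven-membered ring on the epoxy aldehyde through a chelated chair (C9 equatorial, C1 anti to the oxirane C9–O bond in the polar Felkin–Anh sense), which sets C10 (R, OH α) and quaternary C1 (CH3-15 anti to the new C10–O bond) while only sp3 carbons and a ketone, not a ring double bond, span the trans-oxirane and the competing six-membered closure through C5 is excluded (it would need a trans-bicyclo[4.1.0]heptane); SmI2 (two electrons from divalent samarium) then cleaves the C5–S bond α to the C6 ketone to the ring-held trivalent samarium enolate, which is regiodefined at C5 and lies away from C7 so that the epoxide is not opened by β-elimination, and which adds to C4 of the aluminium-activated β-silyloxy enone arm with O4 chelated toward O6 and isopropyl outside, the C2 arm reaching the β-face of C5 across the wide C10–C1–C5–C6 torsion of the twisted ring so that H-5 ends α (trans ring fusion); the closest known reactions are the Me2AlSPh-triggered Michael–aldol coupling of enones with aldehydes and SmI2 Reformatsky-type aldol cyclisations of α-heterosubstituted ketones, and the order C10–C1 then C4–C5 copies the two closures presumed for the cyclase.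

Step 9
Reactants: 18 (8R,9R)-8,9-epoxy-4β,10α-dihydroxy-5αH-daucane-2,6-dione
Product: 19 (8R,9R)-8,9-epoxy-4β-hydroxy-10α-(triethylsilyloxy)-5αH-daucane-2,6-dione
Conditions: Et3SiCl (1.2 equiv), imidazole, DMF, 0 °C
Reagents that add atoms: chlorotriethylsilane, CC[Si](Cl)(CC)CC
Why: silylation of the secondary C10 hydroxyl only (the tertiary C4 hydroxyl is inert), so that C4-OH alone directs step 10 and C10-OH stays out of the acylations.

Step 10
Reactants: 19 (8R,9R)-8,9-epoxy-4β-hydroxy-10α-(triethylsilyloxy)-5αH-daucane-2,6-dione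
Product: 20 (8R,9R)-8,9-epoxy-10α-(triethylsilyloxy)-5αH-daucane-2α,4β,6α-triol
Conditions: Me4NBH(OAc)3 (8 equiv), MeCN/AcOH (4:1), −35 °C
Reagents that add atoms: none
Why: Evans–Saksena hydroxyl-directed reduction: hydride bound at the 4β-oxygen is delivered intramolecularly to the β-face of both β-keto groups, giving the 1,3-anti diols (6α-OH and 2α-OH).

Step 11
Reactants: 20 (8R,9R)-8,9-epoxy-10α-(triethylsilyloxy)-5αH-daucane-2α,4β,6α-triol
Product: 21 (8R,9R)-8,9-epoxy-2α,4β-dihydroxy-10α-(triethylsilyloxy)-5αH-daucan-6α-yl 3,4-dimethoxybenzoate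
Conditions: 3,4-dimethoxybenzoyl chloride (1.1 equiv), pyridine, 4-(dimethylamino)pyridine (5 mol%), CH2Cl2, −20 → 0 °C
Reagents that add atoms: 3,4-dimethoxybenzoyl chloride, COc1ccc(cc1OC)C(Cl)=O
Why: nucleophile-catalysed acylation; the C6 hydroxyl (flanked by CH2 and CH) reacts before the neopentyl C2 hydroxyl and the tertiary C4 hydroxyl does not react, with no stereocentre touched.

Step 12
Reactants: 21 (8R,9R)-8,9-epoxy-2α,4β-dihydroxy-10α-(triethylsilyloxy)-5αH-daucan-6α-yl 3,4-dimethoxybenzoate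
Product: 22 (8R,9R)-2α-acetoxy-8,9-epoxy-4β-hydroxy-10α-(triethylsilyloxy)-5αH-daucan-6α-yl 3,4-dimethoxybenzoate
Conditions: Ac2O, Et3N, 4-(dimethylamino)pyridine (0.2 equiv), CH2Cl2, rt
Reagents that add atoms: acetic anhydride, CC(=O)OC(C)=O
Why: 4-(dimethylamino)pyridine-catalysed acetylation of the only remaining secondary hydroxyl, with retention at C2.

Step 13
Reactants: 22 (8R,9R)-2α-acetoxy-8,9-epoxy-4β-hydroxy-10α-(triethylsilyloxy)-5αH-daucan-6α-yl 3,4-dimethoxybenzoate
Product: 23 (1R,2R,4S,5R,6R,8R,9R,10R)-2α-acetoxy-8,9-epoxy-4β,10α-dihydroxy-5αH-daucan-6α-yl 3,4-dimethoxybenzoate (target)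
Conditions: Bu4NF (1.2 equiv), AcOH (1.2 equiv), THF, 0 °C
Reagents that add atoms: none
Why: fluoride cleavage of the Si–O bond, buffered with acetic acid so that neither ester migrates nor the strained epoxide opens, gives the target.

**Compound list**

1 | geraniol, (2E)-3,7-dimethylocta-2,6-dien-1-ol | OC/C=C(\C)CCC=C(C)C | starting material
2 | [(2R,3R)-3-methyl-3-(4-methylpent-3-en-1-yl)oxiran-2-yl]methanol | OC[C@H]1O[C@]1(C)CCC=C(C)C | intermediate
3 | 3-[(2R,3R)-3-(hydroxymethyl)-2-methyloxiran-2-yl]propanal | OC[C@H]1O[C@]1(C)CCC=O | intermediate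
4 | 3-chlorobutan-2-one (racemic) | CC(=O)C(C)Cl | starting material
5 | triphenylphosphine | c1ccc(cc1)P(c1ccccc1)c1ccccc1 | starting material
6 | (3-oxobutan-2-yl)triphenylphosphonium chloride | CC(=O)C(C)[P+](c1ccccc1)(c1ccccc1)c1ccccc1.[Cl-] | intermediate
7 | 3-(triphenylphosphoranylidene)butan-2-one | CC(=O)C(C)=P(c1ccccc1)(c1ccccc1)c1ccccc1 | intermediate
8 | methyl 2-methylpropanoate | COC(=O)C(C)C | starting material
9 | lithium 3-(triphenylphosphoranylidene)but-1-en-2-olate | [Li+].[O-]C(=C)C(C)=P(c1ccccc1)(c1ccccc1)c1ccccc1 | intermediate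
10 | 6-methyl-2-(triphenylphosphoranylidene)heptane-3,5-dione | CC(C)C(=O)CC(=O)C(C)=P(c1ccccc1)(c1ccccc1)c1ccccc1 | intermediate
11 | (2R)-2-(anilinooxy)-3-[(2R,3R)-3-(hydroxymethyl)-2-methyloxiran-2-yl]propanal | OC[C@H]1O[C@]1(C)C[C@@H](ONc1ccccc1)C=O | intermediate
12 | (6E,8R)-8-(anilinooxy)-9-[(2R,3R)-3-(hydroxymethyl)-2-methyloxiran-2-yl]-2,6-dimethylnon-6-ene-3,5-dione | OC[C@H]1O[C@]1(C)C[C@@H](ONc1ccccc1)/C=C(\C)C(=O)CC(=O)C(C)C | intermediate
13 | (6E,8R)-8-hydroxy-9-[(2R,3R)-3-(hydroxymethyl)-2-methyloxiran-2-yl]-2,6-dimethylnon-6-ene-3,5-dione | OC[C@H]1O[C@]1(C)C[C@@H](O)/C=C(\C)C(=O)CC(=O)C(C)C | intermediate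
14 | (2S,3R)-3-[(3E)-4,8-dimethyl-2,5,7-trioxonon-3-en-1-yl]-3-methyloxirane-2-carbaldehyde | O=C[C@H]1O[C@]1(C)CC(=O)/C=C(\C)C(=O)CC(=O)C(C)C | intermediate
15 | (2S,3R)-3-[(3E,6Z)-4,8-dimethyl-2,5-dioxo-7-(trimethylsilyloxy)nona-3,6-dien-1-yl]-3-methyloxirane-2-carbaldehyde | O=C[C@H]1O[C@]1(C)CC(=O)/C=C(\C)C(=O)/C=C(\O[Si](C)(C)C)C(C)C | intermediate
16 | seven-membered thio-aldolate (daucane numbers): 6-oxocycloheptane with trans-fused (8R,9R)-8,9-epoxide, 10α-O-AlMe2, 1β-CH3, 1α-[(2Z)-4-methyl-3-(trimethylsilyloxy)pent-2-enoyl] arm and 5-SPh (both C5 epimers) | C1(Sc2ccccc2)C(=O)C[C@@]2(C)O[C@@H]2[C@H](O[Al](C)C)[C@]1(C)C(=O)/C=C(\O[Si](C)(C)C)C(C)C | intermediate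
17 | ring samarium enolate (daucane numbers): C5=C6 enolate O-SmI2 of 16 after loss of SPh, other groups as in 16 | C1=C(O[Sm](I)I)C[C@@]2(C)O[C@@H]2[C@H](O[Al](C)C)[C@]1(C)C(=O)/C=C(\O[Si](C)(C)C)C(C)C | intermediate
18 | (8R,9R)-8,9-epoxy-4β,10α-dihydroxy-5αH-daucane-2,6-dione (oxirane trans-fused: O–C8 β, O–C9 α) | O=C2C[C@@]3(C)O[C@@H]3[C@H](O)[C@]3(C)C(=O)C[C@](O)(C(C)C)[C@@H]23 | intermediate
19 | (8R,9R)-8,9-epoxy-4β-hydroxy-10α-(triethylsilyloxy)-5αH-daucane-2,6-dione | O=C2C[C@@]3(C)O[C@@H]3[C@H](O[Si](CC)(CC)CC)[C@]3(C)C(=O)C[C@](O)(C(C)C)[C@@H]23 | intermediate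
20 | (8R,9R)-8,9-epoxy-10α-(triethylsilyloxy)-5αH-daucane-2α,4β,6α-triol | O[C@@H]2C[C@@]3(C)O[C@@H]3[C@H](O[Si](CC)(CC)CC)[C@]3(C)[C@H](O)C[C@](O)(C(C)C)[C@@H]23 | intermediate
21 | (8R,9R)-8,9-epoxy-2α,4β-dihydroxy-10α-(triethylsilyloxy)-5αH-daucan-6α-yl 3,4-dimethoxybenzoate | COc1ccc(C(=O)O[C@@H]2C[C@@]3(C)O[C@@H]3[C@H](O[Si](CC)(CC)CC)[C@]3(C)[C@H](O)C[C@](O)(C(C)C)[C@@H]23)cc1OC | intermediate
22 | (8R,9R)-2α-acetoxy-8,9-epoxy-4β-hydroxy-10α-(triethylsilyloxy)-5αH-daucan-6α-yl 3,4-dimethoxybenzoate | COc1ccc(C(=O)O[C@@H]2C[C@@]3(C)O[C@@H]3[C@H](O[Si](CC)(CC)CC)[C@]3(C)[C@H](OC(C)=O)C[C@](O)(C(C)C)[C@@H]23)cc1OC | intermediate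
23 | (1R,2R,4S,5R,6R,8R,9R,10R)-2α-acetoxy-8,9-epoxy-4β,10α-dihydroxy-5αH-daucan-6α-yl 3,4-dimethoxybenzoate | COc1ccc(C(=O)O[C@@H]2C[C@@]3(C)O[C@@H]3[C@H](O)[C@]3(C)[C@H](OC(C)=O)C[C@](O)(C(C)C)[C@@H]23)cc1OC | target

**Step count and risks**

Total step count: 13. Longest linear sequence: 11 (steps 1, 2 and 5–13; steps 3 and 4 make the ylide).

Steps most likely to fail:

Step 8 (one-flask bicyclization). The aluminium thiolate may open the epoxide or stay on the aldehyde. The seven-membered ring must close across a trans-oxirane. The five-membered ring may close cis-fused, because an enolate normally takes its tether on the face of C2; the trans outcome drawn is the least certain stereochemical call in the route.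

Step 10 (double directed reduction). The tertiary hydroxyl may bind boron too slowly, and the strained epoxide or the silyl ether may not survive acetic acid. The fallback sets out from 18, needs no silyl group and uses no acid. Et2BOMe/NaBH4 (THF/MeOH, −78 °C, Narasaka–Prasad) reduces the C2 ketone, chelated to the free C10 hydroxyl, to the syn diol trihydroxy ketone F1. SmI2 in THF/MeOH at 0 °C reduces the C6 ketone through its chelate with C4-OH to the anti diol, giving tetrol F2. 3,4-Dimethoxybenzoyl chloride/pyridine acylates the least hindered C6 hydroxyl to veratrate F3. Ac2O (1.05 equiv, pyridine, 0 °C) acetylates C2-OH in preference to the epoxide-flanked C10-OH, coming back to the route at 23.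

Step 5 (aminoxylation/Wittig in one flask). The α-methyl keto ylide is sluggish and the α-anilinooxy aldehyde may eliminate or decompose before it is trapped. The fallback sets out from 3 and puts the C6 oxygen in after the olefination. Wittig reaction of 3 with 10 (toluene, 80 °C) gives enone F4. CrO3·3,5-dimethylpyrazole (CH2Cl2, −20 °C) then oxidises the allylic methylene γ to the enone carbonyl to the ketone and the primary alcohol to the aldehyde, coming back to the route at 14.

**Further compounds**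

F1 | step 10 | (8R,9R)-8,9-epoxy-2α,4β,10α-trihydroxy-5αH-daucan-6-one | O=C2C[C@@]3(C)O[C@@H]3[C@H](O)[C@]3(C)[C@H](O)C[C@](O)(C(C)C)[C@@H]23
F2 | step 10 | (8R,9R)-8,9-epoxy-5αH-daucane-2α,4β,6α,10α-tetrol | O[C@@H]2C[C@@]3(C)O[C@@H]3[C@H](O)[C@]3(C)[C@H](O)C[C@](O)(C(C)C)[C@@H]23
F3 | step 10 | (8R,9R)-8,9-epoxy-2α,4β,10α-trihydroxy-5αH-daucan-6α-yl 3,4-dimethoxybenzoate | COc1ccc(C(=O)O[C@@H]2C[C@@]3(C)O[C@@H]3[C@H](O)[C@]3(C)[C@H](O)C[C@](O)(C(C)C)[C@@H]23)cc1OC
F4 | step 5 | (6E)-9-[(2R,3R)-3-(hydroxymethyl)-2-methyloxiran-2-yl]-2,6-dimethylnon-6-ene-3,5-dione | OC[C@H]1O[C@]1(C)CC/C=C(\C)C(=O)CC(=O)C(C)C
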